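## Structural features

The target is a guaiane diester in which a cyclopentenone (ring A, C1–C5) is fused through the C1–C5 bond to a cycloheptane (ring B, C1 and C5–C10); guaiane numbering is used for all intermediates. Ring A holds the C3 ketone and the tetrasubstituted C4=C5 alkene with the C15 methyl on C4. Ring B carries the C14 methyl on C10, the methacrylate on O8 and, on C7, the carbinol carbon C11 with two methyls and a tertiary acetate. The four stereocentres form two adjacent pairs, C1/C10 and C7/C8, and H1, the C14 methyl, O8 and the C7–C11 bond all lie on one face of ring B (1R,7S,8R,10S). The fragile groups are the methacrylate (polymerisable and destroyed by organometallic and reducing reagents), the tertiary acetate (ionises in acid, can migrate to O8 under base) and H1, which is γ to the enone and can epimerise through the dienol. The real difficulty is to close the seven-membered ring while relating the cis C7/C8 pair to the C1/C10 pair across C5, which is trigonal in the target and cannot relay configuration. The key step exploits the fact that C5, the β-carbon of the ring A enone, is bonded to C6, whose neighbour C7 bears C11. With C5 as a ketone, C6=C7 as the alkene of a 2-substituted acrylate and C11 as its carboxyl carbon, ring B closes by reductive C5–C6 bond formation and the C5 oxygen lactonises onto C11; this temporary C5–O–C11 bridge fixes C7, its oxygen is later lost as C4=C5 forms, and its carbonyl becomes the C11 carbinol.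

## Logic of the disconnections

20 to 19: the O8–acyl bond is cut last, because the methacrylate would not survive the organolithium, the reductant or the fluoride used earlier. This leaves one free secondary hydroxyl. The forward acylation must be mild enough not to move the acetyl group from O11 to O8.

19 to 18: the O8–Si bond is cut. O8 has to stay masked from the Baylis–Hillman stage to the enone, and the mask must be a poor leaving group and a poor ligand. Its removal must avoid alkoxide conditions.

18 to 16 (through 17): the C4=C5 alkene is traced back to a C5 acetate β to the C3 carbonyl, and that carbonyl to its ketal. The ring-fusion oxygen at C5 is what remains of the bridge, and as a β-acyloxy group it can leave only toward C4, so C1 is never trigonal. The enone is thereby replaced by a saturated, fully defined bicycle. The forward step needs a ketal cleavage that spares a tertiary acetate and a silyl ether.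

16 to 14: both C11–methyl bonds and both acetyl C–O bonds are cut, which returns the lactone. A carbinol carbon with two identical methyls is the double adduct of a carboxyl derivative, and the lactone supplies O11 and O5 in the right places. The forward step must add twice without enolising the intermediate methyl ketone and must acylate two hindered alkoxides.

14 to 12 (key): the C5–C6 bond and the lactone C11–O5 bond are cut. Both rings of the bridged system and the centres C5 and C7 disappear, leaving a monocyclic ketone with an acyclic acrylate side chain. The forward step demands that 7-endo ketyl addition beats simple reduction and β-elimination of the C8 siloxide, and that the ring closes on the face of the ketyl that gives cis fusion. The ester of 12 is an activated one, so lactonisation is fast.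

12 to 11: the O8–Si bond is cut; the forward silylation must not touch the ketone or the ketal.

11 to 9 and 10: the C7–C8 bond is cut, the Baylis–Hillman retron of a β-hydroxy-α-methylene ester. This removes the C8 stereocentre and returns an aldehyde and a three-carbon acrylate. The forward step needs catalyst control at C8, because C10 is too remote to direct it; this is why 10 is an activated acrylate, the kind for which the amine-catalysed asymmetric variant is dependable, and why its ester group is kept in 12.

9 to 7 and 8: the C1–C10 bond is cut, the conjugate-addition retron of the 1,5-relationship between the C5 ketone and the C8 aldehyde. Both C1 and C10 vanish, leaving an achiral four-carbon enal and a racemic enol ether. The forward step must control the enal face (C10) and the relative topicity (C1).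

7 to 5 (through 6): the O–Si bond of the enol ether is cut. The forward enolisation must occur at C1 and not at C4, where an enolate would expel a ketal oxygen.

5 to 4 to 2 to 1: the C5 carbonyl is traced to an alcohol, the alcohol to hydration of the ring alkene, and the C3 ketal to an enone carbonyl. Direct monoketalisation of an enolised 1,3-diketone would stop at the vinylogous ester, so the ketal is made first from an enone and the C5 oxygen is added afterwards. The forward steps need anti-Markovnikov hydration and a neutral oxidation, since the β-keto ketal eliminates easily.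

## Other disconnections considered

Alternative 1: The cut is C6–C7, made together with cleavage of the C1–C9 bond of a cyclopropane (C1–C9–C10) spiro-fused to ring A. On warming, the cis-dialkenylcyclopropane unit would undergo a Cope rearrangement to A1, in which ring B appears with the C8 silyl enol ether, a C1=C5 alkene and the C7 side chain already bearing the protected C11 oxygen. In its favour, the step is concerted and needs no reagent, and its boat transition state transfers the cyclopropane configuration and the enol ether geometry to C10 and C7 in one event. Against it here, C1 is trigonal in A1 and must be created later by protonation when the ring A dienol ether is hydrolysed, with only C10 to guide it. C8 arrives as a ketone equivalent that needs a separate diastereoselective reduction, C7 then sits α to that ketone, and the strained, electron-rich rearrangement substrate must be assembled cis and enantioenriched over several steps. On mechanism this alternative is the better one, being stereospecific with no competing reduction or elimination, and it also sets C10, which the chosen plan must take from a Michael step. On structure the chosen plan is better, because 14 holds all four stereocentres of 20 whereas A1 holds two. On step economy the two are judged about equal, since what A1 saves after its key step is spent on building the cyclopropane.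

Alternative 2: The cut is C7–C8. In the forward sense BF3·OEt2 in acetic acid would activate a C8 aldehyde, the trisubstituted C7=C11 alkene of a prenyl group on C5 would attack it to close ring B, and acetic acid would capture the tertiary C11 cation, giving A2, which is identical with 19. In its favour, one step forms the ring, both C7 and C8 and the tertiary acetate; no protecting group is needed; its substrate is reachable from 9; and it ends one acylation from 20. Against it here, C11 carries two identical methyls, so the alkene geometry encodes nothing, and the C7/C8 relationship and its relation to C1/C10 rest on the conformational preference of a seven-membered cationic closure. A carbonyl–ene pathway, proton loss from the C11 cation and acid-induced epimerisation at C1 all compete. On step economy and protecting-group economy this alternative is clearly the better plan (about five operations from 9 to A2 against six to 19), and in mechanistic simplicity it is the equal of the chosen one. It is weaker in stereochemical assurance, because the chosen plan sets C8 by catalyst control and C7 by the geometric constraint of the lactone bridge. It is therefore kept as the fallback for the key step.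

Alternative 3: The cuts are C6–C7 and C9–C10. In the forward sense Rh2(PTAD)4 (dirhodium tetrakis[(1-adamantyl)(N-phthalimido)acetate]; ligand enantiomer chosen to furnish the 10S product) would generate a siloxy-substituted vinylcarbenoid that cyclopropanates an exocyclic C5=C6 methylene on ring A, and the cis-divinylcyclopropane so formed would rearrange (C9–C10) to A3. In its favour, it is convergent, intermolecular and catalytic, it builds ring B from two small pieces in one flask, and it sets C10 by catalyst control while delivering C11 as an ester and O8 as an enol ether. Against it here, A3 keeps only C10: C1=C5 and C7=C8 are alkenes, so C1 must later come from a protonation when the alkene moves into conjugation and C7/C8 from reduction of a β-keto ester. The exocyclic diene partner must also react only at its methylene terminus and not isomerise into the ring. This alternative is better than the chosen plan in convergence and in how C10 is controlled, and about equal in the number of steps to the bicyclic core. It is weaker in that three stereocentres remain open after its key step, whereas the chosen plan leaves none.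

Key step: step 8

Assumption 1: C4 (α to the C5 ketone and next to the ketal carbon) is configurationally labile and is not a stereocentre of 20; compounds 9 to 17 are drawn as the epimer with the C4 methyl trans to the C1 side chain, the one expected from the matched Michael addition, and the C4 epimer would converge at 18.

Assumption 2: the (2R,5R)-imidazolidinone is taken to expose the Si face of C3 of 8 and β-isocupreidine to give the (R)-carbinol, the senses these catalysts show with other carbon nucleophiles and with aliphatic aldehydes.

## Route

Step 1
Reactants: 1 2-methylcyclopent-2-en-1-one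
Product: 2 6-methyl-1,4-dioxaspiro[4.4]non-6-ene
Conditions: Me3SiOCH2CH2OSiMe3, Me3SiOTf (cat.), CH2Cl2, −78 °C → −20 °C
Reagents that add atoms: 1,2-bis(trimethylsilyloxy)ethane, C[Si](C)(C)OCCO[Si](C)(C)C
Why: Silyl-transfer ketalisation under aprotic, low-temperature conditions converts the enone carbonyl (the future C3) into the dioxolane without moving the trisubstituted alkene and without conjugate addition of the diol; formation of hexamethyldisiloxane drives it.

Step 2
Reactants: 2 6-methyl-1,4-dioxaspiro[4.4]non-6-ene
Product: 4 trans-6-methyl-1,4-dioxaspiro[4.4]nonan-7-ol (racemic), via B-alkyl-9-borabicyclononane 3 (not isolated)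
Conditions: 9-BBN, THF, 0 °C → 50 °C; then NaOH, H2O2, H2O, 0 °C → rt
Reagents that add atoms: hydrogen peroxide, OO
Why: Hydroboration–oxidation places boron on the less substituted alkene carbon, which is also the one remote from the ketal, so no β-alkoxyborane that could eliminate is formed; syn addition gives the trans alcohol, whose configuration is erased in the next step.

Step 3
Reactants: 4 trans-6-methyl-1,4-dioxaspiro[4.4]nonan-7-ol (racemic)
Product: 5 6-methyl-1,4-dioxaspiro[4.4]nonan-7-one (racemic)
Conditions: (n-Pr4N)RuO4 (cat.), N-methylmorpholine N-oxide, 4 Å MS, CH2Cl2, rt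
Reagents that add atoms: none
Why: Ley–Griffith oxidation is neutral, so the acid- and base-sensitive β-keto ketal (the C5 ketone next to the C4 methine and the C3 ketal) should be obtained without β-elimination of a ketal oxygen.

Step 4
Reactants: 5 6-methyl-1,4-dioxaspiro[4.4]nonan-7-one (racemic)
Product: 7 trimethyl[(6-methyl-1,4-dioxaspiro[4.4]non-7-en-7-yl)oxy]silane (racemic), via lithium enolate 6 (not isolated)
Conditions: LiN(i-Pr)2, THF, −78 °C; Me3SiCl, −78 °C → 0 °C
Reagents that add atoms: chlorotrimethylsilane, C[Si](C)(C)Cl
Why: Kinetic enolisation with a hindered amide removes a proton from the unhindered α-methylene (C1) and not from the tertiary C4–H flanked by the ketal, so the enolate formed has no β-leaving group; O-silylation traps it as the regiodefined silyl enol ether.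

Step 5
Reactants: 7 trimethyl[(6-methyl-1,4-dioxaspiro[4.4]non-7-en-7-yl)oxy]silane (racemic); 8 (E)-but-2-enal
Product: 9 (3S)-3-[(6R,8R)-6-methyl-7-oxo-1,4-dioxaspiro[4.4]nonan-8-yl]butanal
Conditions: (2R,5R)-5-benzyl-2-tert-butyl-3-methylimidazolidin-4-one·CF3CO2H (20 mol %), H2O (2 equiv), CH2Cl2, −40 °C; 7 (2 equiv)
Reagents that add atoms: none
Why: Iminium-catalysed Mukaiyama–Michael addition: the imidazolidinone converts 8 into an (E)-iminium ion, which favours 1,4- over 1,2-attack and shields one face so that the enol ether adds to the Si face of the β-carbon (10S); the 1R centre should follow from a synclinal open transition state with like topicity (Si face of the enol ether carbon), and because attack anti to the C4 methyl reinforces this for the (6R)-enantiomer of 7, that enantiomer is the matched partner and 7 is used in excess.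

Step 6
Reactants: 9 (3S)-3-[(6R,8R)-6-methyl-7-oxo-1,4-dioxaspiro[4.4]nonan-8-yl]butanal; 10 1,1,1,3,3,3-hexafluoropropan-2-yl prop-2-enoate
Product: 11 1,1,1,3,3,3-hexafluoropropan-2-yl (3R,5S)-3-hydroxy-5-[(6R,8R)-6-methyl-7-oxo-1,4-dioxaspiro[4.4]nonan-8-yl]-2-methylidenehexanoate
Conditions: β-isocupreidine (10 mol %), DMF, −55 °C
Reagents that add atoms: none
Why: Asymmetric Baylis–Hillman reaction: the quinuclidine nitrogen adds to the activated acrylate and the phenolic hydroxyl of the catalyst organises the aldol step by hydrogen bonding, so the 8R carbinol should form under catalyst control irrespective of the remote C10 centre; the hindered ketone is not electrophilic enough to compete and the low temperature protects C1 and C4 from enolisation.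

Step 7
Reactants: 11 1,1,1,3,3,3-hexafluoropropan-2-yl (3R,5S)-3-hydroxy-5-[(6R,8R)-6-methyl-7-oxo-1,4-dioxaspiro[4.4]nonan-8-yl]-2-methylidenehexanoate
Product: 12 1,1,1,3,3,3-hexafluoropropan-2-yl (3R,5S)-3-(tert-butyldimethylsilyloxy)-5-[(6R,8R)-6-methyl-7-oxo-1,4-dioxaspiro[4.4]nonan-8-yl]-2-methylidenehexanoate
Conditions: t-BuMe2SiOTf, 2,6-lutidine, CH2Cl2, −78 °C
Reagents that add atoms: tert-butyldimethylsilyl trifluoromethanesulfonate, CC(C)(C)[Si](C)(C)OS(=O)(=O)C(F)(F)F
Why: O-Silylation of the allylic alcohol with a silyl triflate and a hindered, weak base is fast at −78 °C, where neither the ketone is enolised nor the ketal or the activated ester attacked; a bulky, poorly coordinating silyl ether is chosen because O8 must not act as a leaving group or a ligand in step 8.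

Step 8
Reactants: 12 1,1,1,3,3,3-hexafluoropropan-2-yl (3R,5S)-3-(tert-butyldimethylsilyloxy)-5-[(6R,8R)-6-methyl-7-oxo-1,4-dioxaspiro[4.4]nonan-8-yl]-2-methylidenehexanoate
Product: 14 (1R,4R,5R,7S,8R,10S)-8-(tert-butyldimethylsilyloxy)-3,3-ethylenedioxy-5-hydroxy-12,13-dinorguaian-11-oic acid 5,11-lactone, via cyclised hydroxy ester 13 (not isolated)
Conditions: SmI2 (2.5 equiv), MeOH (2.2 equiv), THF (0.01 M), −78 °C → 0 °C
Reagents that add atoms: none
Why: Electron transfer from divalent samarium to the C5 ketone, held to the metal together with the ester carbonyl, gives a ketyl whose carbon adds to C6, the unsubstituted and only polarity-matched terminus of the electron-poor 2-substituted acrylate, so the carbocycle closes 7-endo-trig; a second electron gives the trivalent samarium enolate, which is protonated at C7 to 13, and the C5 alkoxide then closes the γ-lactone by 5-exo-trig acyl substitution on the activated ester with loss of hexafluoropropan-2-ol. The closest known reaction type is the SmI2-mediated reductive coupling of ketones with acrylates with lactonisation in the flask, and its intramolecular ketyl–olefin variants. C5 is controlled by the tether and by ring A: C6 reaches the ketyl carbon from the face that carries the C1 side chain, which is also the face anti to the C4 methyl, so O5 ends cis to H1 (cis fusion). C7 is controlled by the bridge: a one-carbon lactone link can span C5 and C7 only if C11 is cis to O5, and chelation of the enolate oxygen to the samarium alkoxide with protonation from the open face leads to the same 7S centre; material protonated the other way cannot lactonise and stays a separable hydroxy ester. The step needs C–C bond formation to outrun simple carbonyl reduction, which high dilution, the absence of strongly donating additives and the internal chelate should secure, and it needs protonation or acyl transfer to outrun β-elimination of the C8 siloxide, which the bulky silyl ether, the proton source and the low temperature are chosen to secure. C8 and C10 are not touched.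

Step 9
Reactants: 14 (1R,4R,5R,7S,8R,10S)-8-(tert-butyldimethylsilyloxy)-3,3-ethylenedioxy-5-hydroxy-12,13-dinorguaian-11-oic acid 5,11-lactone
Product: 16 (1R,4R,5R,7S,8R,10S)-8-(tert-butyldimethylsilyloxy)-3,3-ethylenedioxyguaiane-5,11-diyl diacetate, via dilithium dialkoxide 15 (not isolated)
Conditions: MeLi (3 equiv), THF, −78 °C → 0 °C; then Ac2O, DMAP (cat.), 0 °C → rt
Reagents that add atoms: methyllithium, [Li]C; acetic anhydride, CC(=O)OC(C)=O
Why: Double 1,2-addition of the organolithium opens the lactone (the bridgehead C7–H of 14 cannot be enolised) to a methyl ketone and then to the C11 carbinol, which is not stereogenic; the two lithium alkoxides are acetylated in the flask, far more readily than the neutral tertiary alcohols, which installs the C11 acetate of the target and turns O5 into a leaving group.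

Step 10
Reactants: 16 (1R,4R,5R,7S,8R,10S)-8-(tert-butyldimethylsilyloxy)-3,3-ethylenedioxyguaiane-5,11-diyl diacetate
Product: 18 (1R,7S,8R,10S)-11-acetoxy-8-(tert-butyldimethylsilyloxy)guai-4-en-3-one, via β-acetoxy ketone 17 (not isolated)
Conditions: PPTS, acetone/H2O, 50 °C; then Et3N, rt
Reagents that add atoms: water, O
Why: Mild acid hydrolysis of the dioxolane unmasks the C3 ketone without ionising the tertiary acetate, and the β-acetoxy ketone then loses acetic acid by E1cB elimination through the C4 enolate; this can only give the conjugated C4=C5 alkene, so C1 stays tetrahedral and either C4 epimer converges.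

Step 11
Reactants: 18 (1R,7S,8R,10S)-11-acetoxy-8-(tert-butyldimethylsilyloxy)guai-4-en-3-one
Product: 19 (1R,7S,8R,10S)-11-acetoxy-8-hydroxyguai-4-en-3-one
Conditions: HF·pyridine, THF/pyridine, 0 °C → rt
Reagents that add atoms: none
Why: Fluoride-induced desilylation in a buffered acidic medium frees O8 without generating an alkoxide, so the C11 acetate should not migrate to O8 and the enone should not be deconjugated through its γ-hydrogen at C1.

Step 12
Reactants: 19 (1R,7S,8R,10S)-11-acetoxy-8-hydroxyguai-4-en-3-one
Product: 20 (1R,7S,8R,10S)-11-acetoxy-3-oxoguai-4-en-8-yl 2-methylprop-2-enoate (CNP0318307.1)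
Conditions: CH2=C(CH3)COCl, Et3N, DMAP (cat.), CH2Cl2, 0 °C → rt
Reagents that add atoms: 2-methylprop-2-enoyl chloride, CC(=C)C(Cl)=O
Why: DMAP-catalysed acylation of the only free hydroxyl installs the methacrylate last, after every reagent that would attack it, and the cold amine conditions should neither polymerise it nor move the neighbouring acetate.

## Compound list

1 | 2-methylcyclopent-2-en-1-one | CC1=CCCC1=O | starting material
2 | 6-methyl-1,4-dioxaspiro[4.4]non-6-ene | CC1=CCCC12OCCO2 | intermediate
3 | 9-(trans-6-methyl-1,4-dioxaspiro[4.4]nonan-7-yl)-9-borabicyclo[3.3.1]nonane (racemic, one enantiomer drawn; not isolated) | C[C@@H]1[C@@H](B3C4CCCC3CCC4)CCC12OCCO2 | intermediate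
4 | trans-6-methyl-1,4-dioxaspiro[4.4]nonan-7-ol (racemic, one enantiomer drawn) | C[C@@H]1[C@@H](O)CCC12OCCO2 | intermediate
5 | 6-methyl-1,4-dioxaspiro[4.4]nonan-7-one (racemic) | CC1C(=O)CCC12OCCO2 | intermediate
6 | lithium 6-methyl-1,4-dioxaspiro[4.4]non-7-en-7-olate (racemic; not isolated) | CC1C([O-])=CCC12OCCO2.[Li+] | intermediate
7 | trimethyl[(6-methyl-1,4-dioxaspiro[4.4]non-7-en-7-yl)oxy]silane (racemic) | CC1C(O[Si](C)(C)C)=CCC12OCCO2 | intermediate
8 | (E)-but-2-enal | C/C=C/C=O | starting material
9 | (3S)-3-[(6R,8R)-6-methyl-7-oxo-1,4-dioxaspiro[4.4]nonan-8-yl]butanal | O=CC[C@H](C)[C@H]1CC2(OCCO2)[C@H](C)C1=O | intermediate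
10 | 1,1,1,3,3,3-hexafluoropropan-2-yl prop-2-enoate | C=CC(=O)OC(C(F)(F)F)C(F)(F)F | starting material
11 | 1,1,1,3,3,3-hexafluoropropan-2-yl (3R,5S)-3-hydroxy-5-[(6R,8R)-6-methyl-7-oxo-1,4-dioxaspiro[4.4]nonan-8-yl]-2-methylidenehexanoate | C=C([C@H](O)C[C@H](C)[C@H]1CC2(OCCO2)[C@H](C)C1=O)C(=O)OC(C(F)(F)F)C(F)(F)F | intermediate
12 | 1,1,1,3,3,3-hexafluoropropan-2-yl (3R,5S)-3-(tert-butyldimethylsilyloxy)-5-[(6R,8R)-6-methyl-7-oxo-1,4-dioxaspiro[4.4]nonan-8-yl]-2-methylidenehexanoate (key-step precursor) | C=C([C@H](O[Si](C)(C)C(C)(C)C)C[C@H](C)[C@H]1CC2(OCCO2)[C@H](C)C1=O)C(=O)OC(C(F)(F)F)C(F)(F)F | intermediate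
13 | 1,1,1,3,3,3-hexafluoropropan-2-yl (1R,4R,5R,7S,8R,10S)-8-(tert-butyldimethylsilyloxy)-3,3-ethylenedioxy-5-hydroxy-12,13-dinorguaian-11-oate, present as its trivalent samarium alkoxide (not isolated) | O[C@]12C[C@H](C(=O)OC(C(F)(F)F)C(F)(F)F)[C@H](O[Si](C)(C)C(C)(C)C)C[C@H](C)[C@H]1CC3(OCCO3)[C@@H]2C | intermediate
14 | (1R,4R,5R,7S,8R,10S)-8-(tert-butyldimethylsilyloxy)-3,3-ethylenedioxy-5-hydroxy-12,13-dinorguaian-11-oic acid 5,11-lactone (cis-fused, bridged γ-lactone; key-step product) | O=C1O[C@]23C[C@H]1[C@H](O[Si](C)(C)C(C)(C)C)C[C@H](C)[C@H]2CC4(OCCO4)[C@@H]3C | intermediate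
15 | dilithium (1R,4R,5R,7S,8R,10S)-8-(tert-butyldimethylsilyloxy)-3,3-ethylenedioxyguaiane-5,11-diolate (not isolated) | [Li+].[Li+].[O-][C@]12C[C@H](C(C)(C)[O-])[C@H](O[Si](C)(C)C(C)(C)C)C[C@H](C)[C@H]1CC3(OCCO3)[C@@H]2C | intermediate
16 | (1R,4R,5R,7S,8R,10S)-8-(tert-butyldimethylsilyloxy)-3,3-ethylenedioxyguaiane-5,11-diyl diacetate | CC(=O)O[C@]12C[C@H](C(C)(C)OC(C)=O)[C@H](O[Si](C)(C)C(C)(C)C)C[C@H](C)[C@H]1CC3(OCCO3)[C@@H]2C | intermediate
17 | (1R,4R,5R,7S,8R,10S)-8-(tert-butyldimethylsilyloxy)-3-oxoguaiane-5,11-diyl diacetate (not isolated) | CC(=O)O[C@]12C[C@H](C(C)(C)OC(C)=O)[C@H](O[Si](C)(C)C(C)(C)C)C[C@H](C)[C@H]1CC(=O)[C@@H]2C | intermediate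
18 | (1R,7S,8R,10S)-11-acetoxy-8-(tert-butyldimethylsilyloxy)guai-4-en-3-one | CC(C)(C)[Si](C)(C)O[C@@H]1C[C@H](C)[C@H]2CC(=O)C(C)=C2C[C@@H]1C(C)(C)OC(C)=O | intermediate
19 | (1R,7S,8R,10S)-11-acetoxy-8-hydroxyguai-4-en-3-one | O[C@@H]1C[C@H](C)[C@H]2CC(=O)C(C)=C2C[C@@H]1C(C)(C)OC(C)=O | intermediate
20 | (1R,7S,8R,10S)-11-acetoxy-3-oxoguai-4-en-8-yl 2-methylprop-2-enoate (CNP0318307.1) | C=C(C)C(=O)O[C@@H]1C[C@H](C)[C@H]2CC(=O)C(C)=C2C[C@@H]1C(C)(C)OC(C)=O | target

## Step count and least certain steps

Total step count: 12. Longest linear sequence: 12 steps (1 to 20); 8 and 10 enter as purchased materials.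

Step 8 (key step). Three processes may defeat it. The ketyl may be reduced or protonated before the slow 7-endo closure onto a 1,1-disubstituted alkene takes place, which amounts to plain carbonyl reduction. After the C–C bond has formed, the samarium enolate may expel the C8 siloxide (β-elimination) faster than it is protonated or acylated. The ring may also close on the ketyl face that bears the C4 methyl, giving a trans-fused ring that cannot lactonise in the required sense, so C7 would no longer be controlled. The fallback replaces the C5–C6 closure by a Prins closure of C7–C8; it sets out from 9 and comes back at 19. The aldehyde of 9 is protected chemoselectively (HC(OMe)3, MeOH, PPTS) as the dimethyl acetal (6R,8R)-8-[(2S)-4,4-dimethoxybutan-2-yl]-6-methyl-1,4-dioxaspiro[4.4]nonan-7-one F1. CH2=CHCH2MgBr adds to the hindered C5 ketone and the alkoxide is acetylated in the flask (Ac2O) to the tertiary allyl acetate F2, whose C5 configuration is immaterial. Cross-metathesis with 2-methylbut-2-ene (second-generation Grubbs catalyst RuCl2(=CHPh)(PCy3)(H2IMes)) converts the allyl group into a prenyl group, giving the prenyl acetate F3. PPTS in wet acetone removes both acetals and Et3N eliminates the β-acetoxy group to give the enone aldehyde (4R)-2-methyl-3-(3-methylbut-2-en-1-yl)-4-[(2S)-4-oxobutan-2-yl]cyclopent-2-en-1-one F4. BF3·OEt2 in acetic acid should then close ring B with acetate capture at C11 and give 19; the C7/C8 configuration would in that case rest on the cyclic cationic transition state and not on a lactone bridge.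

Step 5. The catalyst controls the enal face, but C1 depends on the relative topicity of an open transition state, so poor simple diastereoselection at C1 is the main danger. The racemic C4 centre of 7 can add to it when the mismatched enantiomer reacts, and the enol ether can hydrolyse before it adds. The fallback changes the donor activation to enamine catalysis with a doubly activated acceptor, whose synclinal transition state gives the same like relationship of C1 and C10; it sets out from 5 and comes back at 9. Knoevenagel condensation of dibenzyl propanedioate with acetaldehyde gives dibenzyl 2-ethylidenepropanedioate F5. Ketone 5 adds to it through its less substituted enamine under (R)-1-(pyrrolidin-2-ylmethyl)pyrrolidine·CF3CO2H catalysis to give the malonate adduct F6. Hydrogenolysis (H2, Pd/C) gives the malonic acid F7, warming in toluene decarboxylates it to the butanoic acid F8, BH3·SMe2 at 0 °C reduces the carboxylic acid in the presence of the ketone to the primary alcohol F9, and Ley–Griffith oxidation returns 9.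

Step 6. Addition to a β-branched aldehyde may be slow, a second molecule of aldehyde may be consumed in dioxanone formation, catalyst control over C8 may be incomplete, and O8 may close reversibly onto the C5 ketone as a hemiketal. The fallback sets C8 by an auxiliary-controlled aldol reaction followed by selenoxide elimination; it sets out from 9 and comes back at 14. (S)-4-Benzyloxazolidin-2-one is N-acylated with 3-(phenylselanyl)propanoyl chloride to the imide F10. Its dibutylboron enolate (Bu2BOTf, i-Pr2NEt, −78 °C) adds to the aldehyde of 9 in an Evans syn-aldol reaction that fixes 8R, giving the aldol adduct F11. Oxidation of the selenide with H2O2 and syn-elimination of the selenoxide unveil the methylidene group in the α-methylene-β-hydroxy imide F12, and silylation as in step 7 gives the silyl ether F13. This is cyclised under the conditions of step 8, the oxazolidinone being expelled in the lactonisation, to rejoin the route at 14.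

Step 9. The organolithium may enolise the intermediate methyl ketone, after which the C8 siloxide is lost by β-elimination; the silyl group may migrate to a neighbouring alkoxide; and the hindered C5 alkoxide may be acetylated incompletely, which would leave no leaving group for step 10. The fallback separates addition, acetylation and dehydration and changes the elimination to a sulfonate; it sets out from 14 and comes back at 18. The less basic MeMgBr/CeCl3 reagent gives, after aqueous work-up, the 5,11-diol F14. Ac2O, DMAP and Et3N acetylate only the more accessible exocyclic tertiary hydroxyl to give the 11-monoacetate F15. PPTS in wet acetone unmasks the C3 ketone to give the ketol F16. The ring-fusion hydroxyl is then converted into its mesylate (MsCl, Et3N, through the sulfene) and eliminated by E1cB toward C4 to give 18.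

## Further compounds

F1 | step 8 | (6R,8R)-8-[(2S)-4,4-dimethoxybutan-2-yl]-6-methyl-1,4-dioxaspiro[4.4]nonan-7-one | COC(OC)C[C@H](C)[C@H]1CC2(OCCO2)[C@H](C)C1=O
F2 | step 8 | (6R,8R)-8-[(2S)-4,4-dimethoxybutan-2-yl]-6-methyl-7-(prop-2-en-1-yl)-1,4-dioxaspiro[4.4]nonan-7-yl acetate (C7 of the spiro ring drawn for addition anti to the side chain) | COC(OC)C[C@H](C)[C@H]1CC2(OCCO2)[C@H](C)[C@@]1(CC=C)OC(C)=O
F3 | step 8 | (6R,8R)-8-[(2S)-4,4-dimethoxybutan-2-yl]-6-methyl-7-(3-methylbut-2-en-1-yl)-1,4-dioxaspiro[4.4]nonan-7-yl acetate | COC(OC)C[C@H](C)[C@H]1CC2(OCCO2)[C@H](C)[C@@]1(CC=C(C)C)OC(C)=O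
F4 | step 8 | (4R)-2-methyl-3-(3-methylbut-2-en-1-yl)-4-[(2S)-4-oxobutan-2-yl]cyclopent-2-en-1-one | O=CC[C@H](C)[C@H]1CC(=O)C(C)=C1CC=C(C)C
F5 | step 5 | dibenzyl 2-ethylidenepropanedioate | CC=C(C(=O)OCc1ccccc1)C(=O)OCc1ccccc1
F6 | step 5 | dibenzyl 2-{1-[(6R,8R)-6-methyl-7-oxo-1,4-dioxaspiro[4.4]nonan-8-yl]ethyl}propanedioate (side-chain centre configured as C10 of 9) | O=C(OCc1ccccc1)C(C(=O)OCc1ccccc1)[C@H](C)[C@H]1CC2(OCCO2)[C@H](C)C1=O
F7 | step 5 | 2-{1-[(6R,8R)-6-methyl-7-oxo-1,4-dioxaspiro[4.4]nonan-8-yl]ethyl}propanedioic acid (side-chain centre configured as C10 of 9) | OC(=O)C(C(=O)O)[C@H](C)[C@H]1CC2(OCCO2)[C@H](C)C1=O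
F8 | step 5 | (3S)-3-[(6R,8R)-6-methyl-7-oxo-1,4-dioxaspiro[4.4]nonan-8-yl]butanoic acid | OC(=O)C[C@H](C)[C@H]1CC2(OCCO2)[C@H](C)C1=O
F9 | step 5 | (6R,8R)-8-[(2S)-4-hydroxybutan-2-yl]-6-methyl-1,4-dioxaspiro[4.4]nonan-7-one | OCC[C@H](C)[C@H]1CC2(OCCO2)[C@H](C)C1=O
F10 | step 6 | (4S)-4-benzyl-3-[3-(phenylselanyl)propanoyl]-1,3-oxazolidin-2-one | O=C1OC[C@H](Cc2ccccc2)N1C(=O)CC[Se]c1ccccc1
F11 | step 6 | (4S)-4-benzyl-3-acyl-1,3-oxazolidin-2-one syn-aldol adduct of F10 and 9 (C8 hydroxyl R, C7 bearing the phenylselanylmethyl group, remaining centres as in 9) | O=C1OC[C@H](Cc2ccccc2)N1C(=O)[C@@H](C[Se]c1ccccc1)[C@H](O)C[C@H](C)[C@H]1CC2(OCCO2)[C@H](C)C1=O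
F12 | step 6 | (4S)-4-benzyl-3-{(3R,5S)-3-hydroxy-5-[(6R,8R)-6-methyl-7-oxo-1,4-dioxaspiro[4.4]nonan-8-yl]-2-methylidenehexanoyl}-1,3-oxazolidin-2-one | C=C([C@H](O)C[C@H](C)[C@H]1CC2(OCCO2)[C@H](C)C1=O)C(=O)N1C(=O)OC[C@@H]1Cc1ccccc1
F13 | step 6 | (4S)-4-benzyl-3-{(3R,5S)-3-(tert-butyldimethylsilyloxy)-5-[(6R,8R)-6-methyl-7-oxo-1,4-dioxaspiro[4.4]nonan-8-yl]-2-methylidenehexanoyl}-1,3-oxazolidin-2-one | C=C([C@H](O[Si](C)(C)C(C)(C)C)C[C@H](C)[C@H]1CC2(OCCO2)[C@H](C)C1=O)C(=O)N1C(=O)OC[C@@H]1Cc1ccccc1
F14 | step 9 | (1R,4R,5R,7S,8R,10S)-8-(tert-butyldimethylsilyloxy)-3,3-ethylenedioxyguaiane-5,11-diol | O[C@]12C[C@H](C(C)(C)O)[C@H](O[Si](C)(C)C(C)(C)C)C[C@H](C)[C@H]1CC3(OCCO3)[C@@H]2C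
F15 | step 9 | (1R,4R,5R,7S,8R,10S)-8-(tert-butyldimethylsilyloxy)-3,3-ethylenedioxy-5-hydroxyguaian-11-yl acetate | O[C@]12C[C@H](C(C)(C)OC(C)=O)[C@H](O[Si](C)(C)C(C)(C)C)C[C@H](C)[C@H]1CC3(OCCO3)[C@@H]2C
F16 | step 9 | (1R,4R,5R,7S,8R,10S)-8-(tert-butyldimethylsilyloxy)-5-hydroxy-3-oxoguaian-11-yl acetate | O[C@]12C[C@H](C(C)(C)OC(C)=O)[C@H](O[Si](C)(C)C(C)(C)C)C[C@H](C)[C@H]1CC(=O)[C@@H]2C
A1 | alternative 1 | 3-ethoxy-11-(triethylsilyloxy)-8-(trimethylsilyloxy)guaia-1(5),3,8-triene, C7 and C10 configured as in 20 | CCOC1=C(C)C2=C(C1)[C@@H](C)C=C(O[Si](C)(C)C)[C@@H](C(C)(C)O[Si](CC)(CC)CC)C2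
A2 | alternative 2 | (1R,7S,8R,10S)-11-acetoxy-8-hydroxyguai-4-en-3-one (identical with 19) | O[C@@H]1C[C@H](C)[C@H]2CC(=O)C(C)=C2C[C@@H]1C(C)(C)OC(C)=O
A3 | alternative 3 | methyl 8-(tert-butyldimethylsilyloxy)-3,3-ethylenedioxy-12,13-dinorguaia-1(5),7-dien-11-oate, C10 configured as in 20 | COC(=O)C1=C(O[Si](C)(C)C(C)(C)C)C[C@H](C)C2=C(C1)[C@H](C)C3(OCCO3)C2
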